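**Plan**

- Retrosynthesis, cut 1: the CH2–CH2 link between ring B and the dioxane is made as CH=CH by a Wittig reaction and then reduced; this gives phosphonium salt 19 and dioxane aldehyde 35.
- Retrosynthesis, cut 2 (two bonds at once): ring B is numbered as in 14–19 (C1 = CMe2, C2, C3, C4 = CH2, C4a, C8a). Its tetrasubstituted C2=C3 alkene lies between C1 and CH2-4, so C1–C2 and C3–C4 are cut together. This leads to alkyne 11 and the C(=O)–CH2 bond of cyclobutanone 9, which is cis-fused to ring A at C4a/C8a; C1 is the former ketone carbon.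
- Forward, carbocycle: ring A is bought as diene 1; a ketene [2+2] fuses the four-membered ring; the nickel-catalysed two-carbon ring expansion makes ring B; then C1=O becomes CMe2 and SiMe3 becomes CH3.
- Forward, heterocycle: (R)-linalool → aldehyde 23 → aldol → epoxy mesylate 32 → tertiary hydroperoxide → 6-exo closure of the 1,2-dioxane; the fragments are joined and the primary alcohol is oxidised to the acid last.
- Stereochemistry: cis C4a/C8a from the suprafacial [2+2], absolute configuration by sulfoximine resolution. The quaternary peroxy carbon comes from (R)-linalool, inverted once in the epoxide perhydrolysis. The secondary peroxy carbon and the acid α-carbon come from an Evans syn-aldol, the carbinol carbon being inverted once in the ring closure.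

Key step: step 6

Assumption: 1-methylcyclohexa-1,3-diene (1) and (R)-(−)-linalool (20) of high enantiomeric purity are taken as purchasable; the adduct from any minor enantiomer of 20 is a diastereomer of 26 and is removed there.

**Route**

Step 1
Reactants: 1 1-methylcyclohexa-1,3-diene; 2 trichloroacetyl chloride
Product: 4 rac-(1R,6S)-8,8-dichloro-3-methylbicyclo[4.2.0]oct-2-en-7-one, via dichloroketene 3 (not isolated)
Conditions: Zn–Cu couple, POCl3, Et2O, rt, slow addition of 2
Reagents that add atoms: none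
Why: Thermal ketene–alkene [2+2] cycloaddition: dichloroketene adds to the less substituted C3=C4 alkene of 1 with its carbonyl carbon on the unsubstituted diene terminus (methyl-stabilised allyl-cation-like transition state), so C=O sits on the non-allylic and CCl2 on the allylic ring carbon, and the suprafacial addition fixes the cis ring fusion (racemic).

Step 2
Reactants: 4 rac-(1R,6S)-8,8-dichloro-3-methylbicyclo[4.2.0]oct-2-en-7-one
Product: 5 rac-(1R,6S)-3-methylbicyclo[4.2.0]oct-2-en-7-one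
Conditions: Zn, AcOH, 70 °C
Reagents that add atoms: none
Why: Reductive dechlorination of an α,α-dichlorocyclobutanone with zinc in acetic acid is standard and leaves the ring alkene and both ring-fusion centres untouched.

Step 3
Reactants: 5 rac-(1R,6S)-3-methylbicyclo[4.2.0]oct-2-en-7-one; 6 (S)-N,S-dimethyl-S-phenylsulfoximine
Product: 8 (1R,6S,7R)-3-methyl-7-{[(S)-N-methyl-S-phenylsulfonimidoyl]methyl}bicyclo[4.2.0]oct-2-en-7-ol, via lithiated sulfoximine 7 (not isolated)
Conditions: n-BuLi, THF, −78 °C; then 5; NH4Cl (aq); separation of the two diastereomers on SiO2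
Reagents that add atoms: none
Why: Johnson sulfoximine resolution: 1,2-addition of the enantiopure lithiated sulfoximine to the convex face of the strained ketone turns the two enantiomers of 5 into two diastereomeric β-hydroxysulfoximines that should separate by chromatography, and the (1R,6S,7R) isomer is kept (at most half of the material).

Step 4
Reactants: 8 (1R,6S,7R)-3-methyl-7-{[(S)-N-methyl-S-phenylsulfonimidoyl]methyl}bicyclo[4.2.0]oct-2-en-7-ol
Product: 9 (1R,6S)-3-methylbicyclo[4.2.0]oct-2-en-7-one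
Conditions: toluene, 110 °C
Reagents that add atoms: none
Why: Thermal retro-addition of a β-hydroxysulfoximine returns the ketone and the sulfoximine without touching C1 or C6, so 9 should be obtained as a single enantiomer.

Step 5
Reactants: 10 3-(trimethylsilyl)prop-2-yn-1-ol
Product: 11 tert-butyldimethyl{[3-(trimethylsilyl)prop-2-yn-1-yl]oxy}silane
Conditions: t-BuMe2SiCl, imidazole, DMF, rt
Reagents that add atoms: tert-butyl(chloro)dimethylsilane CC(C)(C)[Si](C)(C)Cl
Why: Standard imidazole-promoted silylation of a primary alcohol.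

Step 6
Reactants: 9 (1R,6S)-3-methylbicyclo[4.2.0]oct-2-en-7-one; 11 tert-butyldimethyl{[3-(trimethylsilyl)prop-2-yn-1-yl]oxy}silane
Product: 12 (4aR,8aS)-2-{[tert-butyl(dimethyl)silyl]oxymethyl}-6-methyl-3-(trimethylsilyl)-4a,7,8,8a-tetrahydronaphthalen-1(4H)-one
Conditions: Ni(C8H12)2 (10 mol%), P(C6H11)3 (20 mol%), toluene, 100 °C
Reagents that add atoms: none
Why: Zerovalent nickel couples the ketone carbonyl of 9 with the alkyne by oxidative cyclisation to an oxanickelacyclopentene (C1–C2 bond formed, silicon-bearing carbon on nickel); β-carbon elimination then opens the strained ring at its C(=O)–CH2 bond to a seven-membered nickelacycle, and C(sp3)–C(sp2) reductive elimination forms C3–C4. The closest known reaction type is the nickel-catalysed intermolecular insertion of internal alkynes into cyclobutanones to give cyclohex-2-enones (a formal [4+2] ring expansion). Ring B closes by two-carbon ring expansion of the four-membered ring (net insertion into its C7–C8 σ bond), not by an end-to-end cyclisation, and ring A is a spectator. No stereocentre is created: C1 and C6 of 9 take part in no bond change and reappear as the cis ring-fusion carbons C4a and C8a. The step needs site selectivity for the CH2–C(=O) bond over the CH–C(=O) bond, which the preference of β-carbon elimination for the primary carbon should secure. It also needs alkyne regioselectivity, which the trimethylsilyl group should secure by taking the nickel-bound position, so that the siloxymethyl carbon bonds to the carbonyl carbon (C2) and silicon ends at C3.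

Step 7
Reactants: 12 (4aR,8aS)-2-{[tert-butyl(dimethyl)silyl]oxymethyl}-6-methyl-3-(trimethylsilyl)-4a,7,8,8a-tetrahydronaphthalen-1(4H)-one
Product: 13 (4aR,8aS)-2-{[tert-butyl(dimethyl)silyl]oxymethyl}-1,6-dimethyl-3-(trimethylsilyl)-1,4,4a,7,8,8a-hexahydronaphthalen-1-ol (either C1 epimer)
Conditions: MeLi, CeCl3, THF, −78 °C
Reagents that add atoms: methyllithium [Li]C
Why: Cerium-mediated 1,2-addition of methyllithium to the hindered, enolisable enone suppresses deprotonation at C8a and conjugate addition; the new carbinol centre is destroyed in step 8, so its configuration does not matter.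

Step 8
Reactants: 13 (4aR,8aS)-2-{[tert-butyl(dimethyl)silyl]oxymethyl}-1,6-dimethyl-3-(trimethylsilyl)-1,4,4a,7,8,8a-hexahydronaphthalen-1-ol
Product: 14 tert-butyldimethyl{[(4aR,8aS)-1,1,6-trimethyl-3-(trimethylsilyl)-1,4,4a,7,8,8a-hexahydronaphthalen-2-yl]methoxy}silane
Conditions: Al(CH3)3 (4 equiv), CH2Cl2, −78 °C → rt
Reagents that add atoms: trimethylaluminium C[Al](C)C
Why: Trimethylaluminium-mediated SN1 methylation of a tertiary allylic alcohol: the aluminium alkoxide ionises to the allyl cation, whose silicon-bearing terminus C3 is sterically blocked and electronically disfavoured (α-silyl cation), so methyl should be delivered to C1 to give the gem-dimethyl carbon with the alkene back at C2=C3; C8a cannot epimerise once C1 is sp3.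

Step 9
Reactants: 14 tert-butyldimethyl{[(4aR,8aS)-1,1,6-trimethyl-3-(trimethylsilyl)-1,4,4a,7,8,8a-hexahydronaphthalen-2-yl]methoxy}silane
Product: 15 tert-butyl{[(4aR,8aS)-3-iodo-1,1,6-trimethyl-1,4,4a,7,8,8a-hexahydronaphthalen-2-yl]methoxy}dimethylsilane
Conditions: N-iodosuccinimide, 2,6-lutidine, (CF3)2CHOH/CH2Cl2, 0 °C
Reagents that add atoms: N-iodosuccinimide O=C1CCC(=O)N1I
Why: ipso-Iododesilylation of a vinylsilane: iodonium attack at the silicon-bearing carbon is favoured by β-silyl stabilisation and loss of silicon restores the C2=C3 alkene in place, while iodonium formation at the ring-A alkene is reversible in the non-nucleophilic solvent.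

Step 10
Reactants: 15 tert-butyl{[(4aR,8aS)-3-iodo-1,1,6-trimethyl-1,4,4a,7,8,8a-hexahydronaphthalen-2-yl]methoxy}dimethylsilane
Product: 17 tert-butyldimethyl{[(4aR,8aS)-1,1,3,6-tetramethyl-1,4,4a,7,8,8a-hexahydronaphthalen-2-yl]methoxy}silane, via alkenyllithium 16 (not isolated)
Conditions: t-BuLi (2.1 equiv), Et2O, −78 °C; then MeI, −78 → 0 °C
Reagents that add atoms: iodomethane CI
Why: Iodine–lithium exchange followed by alkylation of the cyclic alkenyllithium with iodomethane installs the C3 methyl group; the silyl ether cannot be eliminated because C2 already carries three carbon substituents.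

Step 11
Reactants: 17 tert-butyldimethyl{[(4aR,8aS)-1,1,3,6-tetramethyl-1,4,4a,7,8,8a-hexahydronaphthalen-2-yl]methoxy}silane
Product: 19 {[(4aR,8aS)-1,1,3,6-tetramethyl-1,4,4a,7,8,8a-hexahydronaphthalen-2-yl]methyl}triphenylphosphonium bromide, via allylic alcohol 18 (not isolated)
Conditions: Ph3P·HBr, MeOH, rt
Reagents that add atoms: triphenylphosphine hydrobromide [Br-].c1ccc(cc1)[PH+](c1ccccc1)c1ccccc1
Why: Acidic methanol removes the primary silyl ether and triphenylphosphine hydrobromide converts the cyclogeraniol-type allylic alcohol by SN1 substitution at the primary allylic terminus into the phosphonium salt, the usual route to cyclogeranyl phosphonium salts.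

Step 12
Reactants: 20 (R)-(−)-linalool [(3R)-3,7-dimethylocta-1,6-dien-3-ol]
Product: 21 (2R)-2-methylpentane-1,2,5-triol
Conditions: O3, CH2Cl2/MeOH, −78 °C; then NaBH4, −78 °C → rt
Reagents that add atoms: ozone [O-][O+]=O
Why: Ozonolysis of both alkenes with reductive (NaBH4) work-up removes C1 and the isopropylidene carbon and gives the triol; the tertiary carbinol centre of linalool is not touched.

Step 13
Reactants: 21 (2R)-2-methylpentane-1,2,5-triol
Product: 22 3-[(4R)-2,2,4-trimethyl-1,3-dioxolan-4-yl]propan-1-ol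
Conditions: Me2C(OMe)2, TsOH (cat.), acetone, rt
Reagents that add atoms: 2,2-dimethoxypropane COC(C)(C)OC
Why: Acetonide formation selects the 1,2-diol (five-membered dioxolane) and leaves the remote primary alcohol free.

Step 14
Reactants: 22 3-[(4R)-2,2,4-trimethyl-1,3-dioxolan-4-yl]propan-1-ol
Product: 23 3-[(4R)-2,2,4-trimethyl-1,3-dioxolan-4-yl]propanal
Conditions: PhI(OAc)2, TEMPO (cat.), CH2Cl2, rt
Reagents that add atoms: none
Why: TEMPO/PhI(OAc)2 oxidation stops at the aldehyde in the absence of water and is mild enough for the acetonide.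

Step 15
Reactants: 24 (4R)-4-benzyl-3-propanoyl-1,3-oxazolidin-2-one; 23 3-[(4R)-2,2,4-trimethyl-1,3-dioxolan-4-yl]propanal
Product: 26 (4R)-4-benzyl-3-{(2R,3S)-3-hydroxy-2-methyl-5-[(4R)-2,2,4-trimethyl-1,3-dioxolan-4-yl]pentanoyl}-1,3-oxazolidin-2-one, via boron enolate 25 (not isolated)
Conditions: Bu2BOTf, i-Pr2NEt, CH2Cl2, −78 → 0 °C; 23, −78 → 0 °C; pH 7 buffer, MeOH, H2O2
Reagents that add atoms: none
Why: Evans syn-aldol: the (Z)-boron enolate reacts through a Zimmerman–Traxler chair in which the (R)-benzyl auxiliary shields one enolate face, which should set (2R,3S) with the existing centre playing no role.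

Step 16
Reactants: 26 (4R)-4-benzyl-3-{(2R,3S)-3-hydroxy-2-methyl-5-[(4R)-2,2,4-trimethyl-1,3-dioxolan-4-yl]pentanoyl}-1,3-oxazolidin-2-one
Product: 27 (2S,3S)-2-methyl-5-[(4R)-2,2,4-trimethyl-1,3-dioxolan-4-yl]pentane-1,3-diol
Conditions: LiBH4, MeOH (1 equiv), Et2O, 0 °C
Reagents that add atoms: none
Why: Reductive cleavage of the imide with LiBH4 gives the primary alcohol and returns the auxiliary without epimerising C2 (the descriptor changes only through the priority rules).

Step 17
Reactants: 27 (2S,3S)-2-methyl-5-[(4R)-2,2,4-trimethyl-1,3-dioxolan-4-yl]pentane-1,3-diol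
Product: 28 (2S,3S)-1-[(tert-butyldiphenylsilyl)oxy]-2-methyl-5-[(4R)-2,2,4-trimethyl-1,3-dioxolan-4-yl]pentan-3-ol
Conditions: t-BuPh2SiCl, imidazole, CH2Cl2, 0 °C
Reagents that add atoms: tert-butyl(chloro)diphenylsilane CC(C)(C)[Si](Cl)(c1ccccc1)c1ccccc1
Why: Selective silylation of the primary over the secondary hydroxyl with the bulky silyl chloride; the carboxyl carbon is kept at the alcohol level so that no β-leaving group ever sits next to a carbonyl.

Step 18
Reactants: 28 (2S,3S)-1-[(tert-butyldiphenylsilyl)oxy]-2-methyl-5-[(4R)-2,2,4-trimethyl-1,3-dioxolan-4-yl]pentan-3-ol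
Product: 29 (2R,5S,6S)-7-[(tert-butyldiphenylsilyl)oxy]-2,6-dimethylheptane-1,2,5-triol
Conditions: AcOH/H2O/THF (3:1:1), 40 °C
Reagents that add atoms: none
Why: Acid hydrolysis of the acetonide with the TBDPS ether surviving; no leaving group is present yet, so no cyclic ether can form.

Step 19
Reactants: 29 (2R,5S,6S)-7-[(tert-butyldiphenylsilyl)oxy]-2,6-dimethylheptane-1,2,5-triol
Product: 31 (2S,3S)-1-[(tert-butyldiphenylsilyl)oxy]-2-methyl-5-[(2R)-2-methyloxiran-2-yl]pentan-3-ol, via primary tosylate 30 (not isolated)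
Conditions: TsCl, Et3N, Bu2SnO (cat.), CH2Cl2, rt; then K2CO3, MeOH, 0 °C
Reagents that add atoms: none
Why: Tin-catalysed selective tosylation of the primary hydroxyl of the 1,2-diol, then 3-exo-tet Williamson closure by the tertiary alkoxide, gives the epoxide with retention at the tertiary carbon because its C–O bond is not broken; the free secondary hydroxyl is only exposed to base, under which it does not open the epoxide.

Step 20
Reactants: 31 (2S,3S)-1-[(tert-butyldiphenylsilyl)oxy]-2-methyl-5-[(2R)-2-methyloxiran-2-yl]pentan-3-ol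
Product: 32 (2S,3S)-1-[(tert-butyldiphenylsilyl)oxy]-2-methyl-5-[(2R)-2-methyloxiran-2-yl]pentan-3-yl methanesulfonate
Conditions: MsCl, Et3N, CH2Cl2, −20 °C
Reagents that add atoms: methanesulfonyl chloride CS(Cl)(=O)=O
Why: Mesylation of the secondary alcohol with retention, under basic conditions that the 2,2-disubstituted epoxide tolerates; from here on no free hydroxyl can attack the epoxide.

Step 21
Reactants: 32 (2S,3S)-1-[(tert-butyldiphenylsilyl)oxy]-2-methyl-5-[(2R)-2-methyloxiran-2-yl]pentan-3-yl methanesulfonate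
Product: 33 (2S,3S,6S)-1-[(tert-butyldiphenylsilyl)oxy]-6-hydroperoxy-7-hydroxy-2,6-dimethylheptan-3-yl methanesulfonate
Conditions: H2O2 (anhydrous, in Et2O, excess), H3PMo12O40 (cat.), rt
Reagents that add atoms: hydrogen peroxide OO
Why: Phosphomolybdic-acid-catalysed perhydrolysis of a 2,2-disubstituted epoxide: hydrogen peroxide should open the activated epoxide at the tertiary carbon with inversion (borderline SN2) to give the (6S) tertiary hydroperoxide, the mesylate being inert to neutral H2O2.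

Step 22
Reactants: 33 (2S,3S,6S)-1-[(tert-butyldiphenylsilyl)oxy]-6-hydroperoxy-7-hydroxy-2,6-dimethylheptan-3-yl methanesulfonate
Product: 34 {(3S,6R)-6-[(2S)-1-[(tert-butyldiphenylsilyl)oxy]propan-2-yl]-3-methyl-1,2-dioxan-3-yl}methanol
Conditions: Cs2CO3, DMF, 0 °C → rt
Reagents that add atoms: none
Why: Intramolecular 6-exo-tet SN2 alkylation of the hydroperoxide anion (much more acidic than the alcohol) by the secondary mesylate closes the 1,2-dioxane with inversion at the CH carbon, turning the syn aldol relationship into the anti relationship of the target; a tertiary hydroperoxide cannot undergo Kornblum–DeLaMare fragmentation.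

Step 23
Reactants: 34 {(3S,6R)-6-[(2S)-1-[(tert-butyldiphenylsilyl)oxy]propan-2-yl]-3-methyl-1,2-dioxan-3-yl}methanol
Product: 35 (3S,6R)-6-{(2S)-1-[(tert-butyldiphenylsilyl)oxy]propan-2-yl}-3-methyl-1,2-dioxane-3-carbaldehyde
Conditions: Dess–Martin periodinane, NaHCO3, CH2Cl2, rt
Reagents that add atoms: none
Why: Dess–Martin oxidation of the neopentyl-type primary alcohol gives an α-peroxy aldehyde that cannot enolise (quaternary α-carbon), and dialkyl peroxides are inert to the periodinane.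

Step 24
Reactants: 19 {[(4aR,8aS)-1,1,3,6-tetramethyl-1,4,4a,7,8,8a-hexahydronaphthalen-2-yl]methyl}triphenylphosphonium bromide; 35 (3S,6R)-6-{(2S)-1-[(tert-butyldiphenylsilyl)oxy]propan-2-yl}-3-methyl-1,2-dioxane-3-carbaldehyde
Product: 37 tert-butyl{(2S)-2-[(3R,6S)-6-methyl-6-{2-[(4aR,8aS)-1,1,3,6-tetramethyl-1,4,4a,7,8,8a-hexahydronaphthalen-2-yl]ethenyl}-1,2-dioxan-3-yl]propoxy}diphenylsilane (E/Z mixture), via phosphorus ylide 36 (not isolated)
Conditions: NaN(SiMe3)2, THF, −78 → 0 °C; then 35, −78 °C → rt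
Reagents that add atoms: none
Why: Wittig olefination of the non-enolisable aldehyde with the semi-stabilised cyclogeranyl-type ylide joins the two fragments; alkene geometry is irrelevant because this bond is reduced next, and cyclic dialkyl peroxides tolerate ylides at low temperature.

Step 25
Reactants: 37 tert-butyl{(2S)-2-[(3R,6S)-6-methyl-6-{2-[(4aR,8aS)-1,1,3,6-tetramethyl-1,4,4a,7,8,8a-hexahydronaphthalen-2-yl]ethenyl}-1,2-dioxan-3-yl]propoxy}diphenylsilane
Product: 38 tert-butyl{(2S)-2-[(3R,6R)-6-methyl-6-{2-[(4aR,8aS)-1,1,3,6-tetramethyl-1,4,4a,7,8,8a-hexahydronaphthalen-2-yl]ethyl}-1,2-dioxan-3-yl]propoxy}diphenylsilane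
Conditions: 2-O2NC6H4SO2NHNH2 (excess), Et3N, CH2Cl2, rt
Reagents that add atoms: none
Why: Diimide reduction: concerted syn transfer of hydrogen should reduce only the 1,2-disubstituted alkene, the tri- and tetrasubstituted alkenes reacting far more slowly, and it leaves the O–O bond intact where catalytic hydrogenation would cleave it.

Step 26
Reactants: 38 tert-butyl{(2S)-2-[(3R,6R)-6-methyl-6-{2-[(4aR,8aS)-1,1,3,6-tetramethyl-1,4,4a,7,8,8a-hexahydronaphthalen-2-yl]ethyl}-1,2-dioxan-3-yl]propoxy}diphenylsilane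
Product: 39 (2S)-2-[(3R,6R)-6-methyl-6-{2-[(4aR,8aS)-1,1,3,6-tetramethyl-1,4,4a,7,8,8a-hexahydronaphthalen-2-yl]ethyl}-1,2-dioxan-3-yl]propan-1-ol
Conditions: HF·pyridine, pyridine, THF, 0 °C → rt
Reagents that add atoms: none
Why: Fluoride cleavage of the silyl ether under buffered, non-basic conditions avoids base-induced Kornblum–DeLaMare fragmentation at the secondary peroxide carbon.

Step 27
Reactants: 39 (2S)-2-[(3R,6R)-6-methyl-6-{2-[(4aR,8aS)-1,1,3,6-tetramethyl-1,4,4a,7,8,8a-hexahydronaphthalen-2-yl]ethyl}-1,2-dioxan-3-yl]propan-1-ol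
Product: 41 (2R)-2-[(3R,6R)-6-methyl-6-{2-[(4aR,8aS)-1,1,3,6-tetramethyl-1,4,4a,7,8,8a-hexahydronaphthalen-2-yl]ethyl}-1,2-dioxan-3-yl]propanoic acid (CNP0122760.1), via aldehyde 40 (not isolated)
Conditions: PhI(OAc)2 (2.5 equiv), TEMPO (cat.), MeCN/H2O, rt
Reagents that add atoms: water O
Why: TEMPO/PhI(OAc)2 oxidation in aqueous acetonitrile takes the primary alcohol through the aldehyde hydrate to the acid without base, so the α-stereocentre and the β-peroxy linkage are not exposed to enolisation or elimination and the alkenes are untouched.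

**Compound list**

1 | 1-methylcyclohexa-1,3-diene | CC1=CC=CCC1 | starting material
2 | trichloroacetyl chloride | ClC(Cl)(Cl)C(Cl)=O | starting material
3 | dichloroketene | ClC(Cl)=C=O | intermediate
4 | rac-(1R,6S)-8,8-dichloro-3-methylbicyclo[4.2.0]oct-2-en-7-one (cis-fused racemate, one enantiomer drawn) | CC1=C[C@H]2C(Cl)(Cl)C(=O)[C@H]2CC1 | intermediate
5 | rac-(1R,6S)-3-methylbicyclo[4.2.0]oct-2-en-7-one (cis-fused racemate, one enantiomer drawn) | CC1=C[C@H]2CC(=O)[C@H]2CC1 | intermediate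
6 | (S)-N,S-dimethyl-S-phenylsulfoximine | C[S@@](=O)(=NC)c1ccccc1 | starting material
7 | lithiated (S)-N,S-dimethyl-S-phenylsulfoximine | [Li]C[S@@](=O)(=NC)c1ccccc1 | intermediate
8 | (1R,6S,7R)-3-methyl-7-{[(S)-N-methyl-S-phenylsulfonimidoyl]methyl}bicyclo[4.2.0]oct-2-en-7-ol | CC1=C[C@H]2C[C@](O)(C[S@@](=O)(=NC)c3ccccc3)[C@H]2CC1 | intermediate
9 | (1R,6S)-3-methylbicyclo[4.2.0]oct-2-en-7-one | CC1=C[C@H]2CC(=O)[C@H]2CC1 | intermediate
10 | 3-(trimethylsilyl)prop-2-yn-1-ol | C[Si](C)(C)C#CCO | starting material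
11 | tert-butyldimethyl{[3-(trimethylsilyl)prop-2-yn-1-yl]oxy}silane | C[Si](C)(C)C#CCO[Si](C)(C)C(C)(C)C | intermediate
12 | (4aR,8aS)-2-{[tert-butyl(dimethyl)silyl]oxymethyl}-6-methyl-3-(trimethylsilyl)-4a,7,8,8a-tetrahydronaphthalen-1(4H)-one | CC1=C[C@H]2CC([Si](C)(C)C)=C(CO[Si](C)(C)C(C)(C)C)C(=O)[C@H]2CC1 | intermediate
13 | (4aR,8aS)-2-{[tert-butyl(dimethyl)silyl]oxymethyl}-1,6-dimethyl-3-(trimethylsilyl)-1,4,4a,7,8,8a-hexahydronaphthalen-1-ol (C1 epimers) | CC1=C[C@H]2CC([Si](C)(C)C)=C(CO[Si](C)(C)C(C)(C)C)C(C)(O)[C@H]2CC1 | intermediate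
14 | tert-butyldimethyl{[(4aR,8aS)-1,1,6-trimethyl-3-(trimethylsilyl)-1,4,4a,7,8,8a-hexahydronaphthalen-2-yl]methoxy}silane | CC1=C[C@H]2CC([Si](C)(C)C)=C(CO[Si](C)(C)C(C)(C)C)C(C)(C)[C@H]2CC1 | intermediate
15 | tert-butyl{[(4aR,8aS)-3-iodo-1,1,6-trimethyl-1,4,4a,7,8,8a-hexahydronaphthalen-2-yl]methoxy}dimethylsilane | CC1=C[C@H]2CC(I)=C(CO[Si](C)(C)C(C)(C)C)C(C)(C)[C@H]2CC1 | intermediate
16 | alkenyllithium from 15 (lithium at C3) | CC1=C[C@H]2CC([Li])=C(CO[Si](C)(C)C(C)(C)C)C(C)(C)[C@H]2CC1 | intermediate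
17 | tert-butyldimethyl{[(4aR,8aS)-1,1,3,6-tetramethyl-1,4,4a,7,8,8a-hexahydronaphthalen-2-yl]methoxy}silane | CC1=C[C@H]2CC(C)=C(CO[Si](C)(C)C(C)(C)C)C(C)(C)[C@H]2CC1 | intermediate
18 | [(4aR,8aS)-1,1,3,6-tetramethyl-1,4,4a,7,8,8a-hexahydronaphthalen-2-yl]methanol | CC1=C[C@H]2CC(C)=C(CO)C(C)(C)[C@H]2CC1 | intermediate
19 | {[(4aR,8aS)-1,1,3,6-tetramethyl-1,4,4a,7,8,8a-hexahydronaphthalen-2-yl]methyl}triphenylphosphonium bromide | CC1=C[C@H]2CC(C)=C(C[P+](c3ccccc3)(c3ccccc3)c3ccccc3)C(C)(C)[C@H]2CC1.[Br-] | intermediate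
20 | (R)-(−)-linalool | C=C[C@](C)(O)CCC=C(C)C | starting material
21 | (2R)-2-methylpentane-1,2,5-triol | OC[C@](C)(O)CCCO | intermediate
22 | 3-[(4R)-2,2,4-trimethyl-1,3-dioxolan-4-yl]propan-1-ol | OCCC[C@]1(C)COC(C)(C)O1 | intermediate
23 | 3-[(4R)-2,2,4-trimethyl-1,3-dioxolan-4-yl]propanal | O=CCC[C@]1(C)COC(C)(C)O1 | intermediate
24 | (4R)-4-benzyl-3-propanoyl-1,3-oxazolidin-2-one | CCC(=O)N1[C@H](Cc2ccccc2)COC1=O | starting material
25 | (Z)-dibutylboron enolate of 24 | C/C=C(/N1[C@H](Cc2ccccc2)COC1=O)OB(CCCC)CCCC | intermediate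
26 | (4R)-4-benzyl-3-{(2R,3S)-3-hydroxy-2-methyl-5-[(4R)-2,2,4-trimethyl-1,3-dioxolan-4-yl]pentanoyl}-1,3-oxazolidin-2-one | O=C1OC[C@@H](Cc2ccccc2)N1C(=O)[C@H](C)[C@@H](O)CC[C@]3(C)COC(C)(C)O3 | intermediate
27 | (2S,3S)-2-methyl-5-[(4R)-2,2,4-trimethyl-1,3-dioxolan-4-yl]pentane-1,3-diol | OC[C@H](C)[C@@H](O)CC[C@]1(C)COC(C)(C)O1 | intermediate
28 | (2S,3S)-1-[(tert-butyldiphenylsilyl)oxy]-2-methyl-5-[(4R)-2,2,4-trimethyl-1,3-dioxolan-4-yl]pentan-3-ol | CC(C)(C)[Si](c1ccccc1)(c1ccccc1)OC[C@H](C)[C@@H](O)CC[C@]2(C)COC(C)(C)O2 | intermediate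
29 | (2R,5S,6S)-7-[(tert-butyldiphenylsilyl)oxy]-2,6-dimethylheptane-1,2,5-triol | CC(C)(C)[Si](c1ccccc1)(c1ccccc1)OC[C@H](C)[C@@H](O)CC[C@@](C)(O)CO | intermediate
30 | (2R,5S,6S)-7-[(tert-butyldiphenylsilyl)oxy]-2,5-dihydroxy-2,6-dimethylheptyl 4-methylbenzenesulfonate | CC(C)(C)[Si](c1ccccc1)(c1ccccc1)OC[C@H](C)[C@@H](O)CC[C@@](C)(O)COS(=O)(=O)c2ccc(C)cc2 | intermediate
31 | (2S,3S)-1-[(tert-butyldiphenylsilyl)oxy]-2-methyl-5-[(2R)-2-methyloxiran-2-yl]pentan-3-ol | CC(C)(C)[Si](c1ccccc1)(c1ccccc1)OC[C@H](C)[C@@H](O)CC[C@]2(C)CO2 | intermediate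
32 | (2S,3S)-1-[(tert-butyldiphenylsilyl)oxy]-2-methyl-5-[(2R)-2-methyloxiran-2-yl]pentan-3-yl methanesulfonate | CC(C)(C)[Si](c1ccccc1)(c1ccccc1)OC[C@H](C)[C@@H](OS(C)(=O)=O)CC[C@]2(C)CO2 | intermediate
33 | (2S,3S,6S)-1-[(tert-butyldiphenylsilyl)oxy]-6-hydroperoxy-7-hydroxy-2,6-dimethylheptan-3-yl methanesulfonate | CC(C)(C)[Si](c1ccccc1)(c1ccccc1)OC[C@H](C)[C@@H](OS(C)(=O)=O)CC[C@](C)(OO)CO | intermediate
34 | {(3S,6R)-6-[(2S)-1-[(tert-butyldiphenylsilyl)oxy]propan-2-yl]-3-methyl-1,2-dioxan-3-yl}methanol | CC(C)(C)[Si](c1ccccc1)(c1ccccc1)OC[C@H](C)[C@H]2CC[C@@](C)(CO)OO2 | intermediate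
35 | (3S,6R)-6-{(2S)-1-[(tert-butyldiphenylsilyl)oxy]propan-2-yl}-3-methyl-1,2-dioxane-3-carbaldehyde | CC(C)(C)[Si](c1ccccc1)(c1ccccc1)OC[C@H](C)[C@H]2CC[C@@](C)(C=O)OO2 | intermediate
36 | phosphorus ylide from 19 | CC1=C[C@H]2CC(C)=C(C=P(c3ccccc3)(c3ccccc3)c3ccccc3)C(C)(C)[C@H]2CC1 | intermediate
37 | tert-butyl{(2S)-2-[(3R,6S)-6-methyl-6-{2-[(4aR,8aS)-1,1,3,6-tetramethyl-1,4,4a,7,8,8a-hexahydronaphthalen-2-yl]ethenyl}-1,2-dioxan-3-yl]propoxy}diphenylsilane (E/Z mixture) | CC1=C[C@H]2CC(C)=C(C=C[C@]3(C)CC[C@H]([C@@H](C)CO[Si](c4ccccc4)(c4ccccc4)C(C)(C)C)OO3)C(C)(C)[C@H]2CC1 | intermediate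
38 | tert-butyl{(2S)-2-[(3R,6R)-6-methyl-6-{2-[(4aR,8aS)-1,1,3,6-tetramethyl-1,4,4a,7,8,8a-hexahydronaphthalen-2-yl]ethyl}-1,2-dioxan-3-yl]propoxy}diphenylsilane | CC1=C[C@H]2CC(C)=C(CC[C@]3(C)CC[C@H]([C@@H](C)CO[Si](c4ccccc4)(c4ccccc4)C(C)(C)C)OO3)C(C)(C)[C@H]2CC1 | intermediate
39 | (2S)-2-[(3R,6R)-6-methyl-6-{2-[(4aR,8aS)-1,1,3,6-tetramethyl-1,4,4a,7,8,8a-hexahydronaphthalen-2-yl]ethyl}-1,2-dioxan-3-yl]propan-1-ol | CC1=C[C@H]2CC(C)=C(CC[C@]3(C)CC[C@H]([C@@H](C)CO)OO3)C(C)(C)[C@H]2CC1 | intermediate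
40 | (2R)-2-[(3R,6R)-6-methyl-6-{2-[(4aR,8aS)-1,1,3,6-tetramethyl-1,4,4a,7,8,8a-hexahydronaphthalen-2-yl]ethyl}-1,2-dioxan-3-yl]propanal | CC1=C[C@H]2CC(C)=C(CC[C@]3(C)CC[C@H]([C@@H](C)C=O)OO3)C(C)(C)[C@H]2CC1 | intermediate
41 | (2R)-2-[(3R,6R)-6-methyl-6-{2-[(4aR,8aS)-1,1,3,6-tetramethyl-1,4,4a,7,8,8a-hexahydronaphthalen-2-yl]ethyl}-1,2-dioxan-3-yl]propanoic acid | CC1=C[C@H]2CC(C)=C(CC[C@]3(C)CC[C@H]([C@@H](C)C(=O)O)OO3)C(C)(C)[C@H]2CC1 | target

**Step count and risks**

Total step count: 27 (steps 1–11 for the carbocyclic fragment, 12–23 for the dioxane fragment, 24–27 after the union).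
Longest linear sequence: 16 steps (20 → 41, steps 12–27).

The three steps most likely to fail:

1. Step 6. The oxidative cyclisation of the hindered silyl alkyne with the ketone at nickel may be so slow that alkyne oligomerisation and catalyst decay outrun insertion, or β-carbon elimination may take the ring-fusion carbon instead of the CH2 carbon. Fallback (sets out from 9, comes back at 18): ring B is built by the classical cation–olefin route instead of C–C insertion. 9 is formylated at its CH2 group and the 2-formylcyclobutanone is opened by retro-Claisen cleavage (HCO2Me, NaH, then NaOMe, MeOH) to methyl (1S,2R)-4-methyl-2-(2-oxoethyl)cyclohex-3-ene-1-carboxylate F1. Excess MeMgBr turns ester and aldehyde into 2-[(1S,2R)-2-(2-hydroxypropyl)-4-methylcyclohex-3-en-1-yl]propan-2-ol F2. Dess–Martin oxidation of the secondary alcohol gives 1-[(1R,6S)-6-(2-hydroxypropan-2-yl)-3-methylcyclohex-2-en-1-yl]propan-2-one F3. Horner–Wadsworth–Emmons olefination (triethyl phosphonoacetate, NaH) gives ethyl 4-[(1R,6S)-6-(2-hydroxypropan-2-yl)-3-methylcyclohex-2-en-1-yl]-3-methylbut-2-enoate F4. Ionisation of the tertiary alcohol with BF3·OEt2 closes ring B by attack of the enoate α-carbon on the cation (as in the geranate to cyclogeranate cyclisation), and NaOEt moves the alkene into conjugation to give ethyl (4aR,8aS)-1,1,3,6-tetramethyl-1,4,4a,7,8,8a-hexahydronaphthalene-2-carboxylate F5. Reduction with (i-Bu)2AlH gives 18, which is taken on to 19 with Ph3P·HBr as in step 11.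

2. Step 21. Ionisation at the tertiary epoxide carbon ahead of backside attack would erode the configuration of the quaternary peroxy carbon, and attack at the primary carbon or reaction of the product hydroperoxide with a second epoxide would consume material. Fallback (sets out from 32, comes back at 34): the order of the two C–O bond formations is reversed so that the epoxide is opened intramolecularly. The mesylate of 32 is displaced with inversion by 2-methoxyprop-2-yl hydroperoxide (CsOH·H2O, DMF) to give tert-butyl{(2S,3R)-3-[(2-methoxypropan-2-yl)peroxy]-2-methyl-5-[(2R)-2-methyloxiran-2-yl]pentyloxy}diphenylsilane F6. Pyridinium p-toluenesulfonate in wet CH2Cl2 then removes the ketal, and the tethered hydroperoxide opens the epoxide at the tertiary carbon by 6-exo attack with inversion to give 34.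

3. Step 24. Addition of the hindered ylide to the hindered aldehyde may be slow enough for the ylide to attack the O–O bond or simply to be quenched. Fallback (sets out from 17, comes back at 37): a Julia–Kocienski olefination replaces the phosphorus ylide by a less basic sulfonyl carbanion. Bu4NF frees 18 from 17. A Mitsunobu reaction with 1-phenyl-1H-tetrazole-5-thiol (PPh3, diisopropyl azodicarboxylate) gives 5-({[(4aR,8aS)-1,1,3,6-tetramethyl-1,4,4a,7,8,8a-hexahydronaphthalen-2-yl]methyl}sulfanyl)-1-phenyl-1H-tetrazole F7. Oxidation with H2O2 and (NH4)6Mo7O24 in EtOH gives the sulfone 5-({[(4aR,8aS)-1,1,3,6-tetramethyl-1,4,4a,7,8,8a-hexahydronaphthalen-2-yl]methyl}sulfonyl)-1-phenyl-1H-tetrazole F8. Deprotonation with KN(SiMe3)2 at −78 °C in the presence of 35 gives 37.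

Further compounds
F1 | step 6 | methyl (1S,2R)-4-methyl-2-(2-oxoethyl)cyclohex-3-ene-1-carboxylate | CC1=C[C@@H](CC=O)[C@@H](C(=O)OC)CC1
F2 | step 6 | 2-[(1S,2R)-2-(2-hydroxypropyl)-4-methylcyclohex-3-en-1-yl]propan-2-ol (carbinol epimers) | CC1=C[C@@H](CC(C)O)[C@@H](C(C)(C)O)CC1
F3 | step 6 | 1-[(1R,6S)-6-(2-hydroxypropan-2-yl)-3-methylcyclohex-2-en-1-yl]propan-2-one | CC1=C[C@@H](CC(C)=O)[C@@H](C(C)(C)O)CC1
F4 | step 6 | ethyl 4-[(1R,6S)-6-(2-hydroxypropan-2-yl)-3-methylcyclohex-2-en-1-yl]-3-methylbut-2-enoate (E/Z mixture) | CC1=C[C@@H](CC(C)=CC(=O)OCC)[C@@H](C(C)(C)O)CC1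
F5 | step 6 | ethyl (4aR,8aS)-1,1,3,6-tetramethyl-1,4,4a,7,8,8a-hexahydronaphthalene-2-carboxylate | CC1=C[C@H]2CC(C)=C(C(=O)OCC)C(C)(C)[C@H]2CC1
F6 | step 21 | tert-butyl{(2S,3R)-3-[(2-methoxypropan-2-yl)peroxy]-2-methyl-5-[(2R)-2-methyloxiran-2-yl]pentyloxy}diphenylsilane | CC(C)(C)[Si](c1ccccc1)(c1ccccc1)OC[C@H](C)[C@H](OOC(C)(C)OC)CC[C@]2(C)CO2
F7 | step 24 | 5-({[(4aR,8aS)-1,1,3,6-tetramethyl-1,4,4a,7,8,8a-hexahydronaphthalen-2-yl]methyl}sulfanyl)-1-phenyl-1H-tetrazole | CC1=C[C@H]2CC(C)=C(CSc3nnnn3-c3ccccc3)C(C)(C)[C@H]2CC1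
F8 | step 24 | 5-({[(4aR,8aS)-1,1,3,6-tetramethyl-1,4,4a,7,8,8a-hexahydronaphthalen-2-yl]methyl}sulfonyl)-1-phenyl-1H-tetrazole | CC1=C[C@H]2CC(C)=C(CS(=O)(=O)c3nnnn3-c3ccccc3)C(C)(C)[C@H]2CC1
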